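Work in fractions of the charge per minute. This flask holds the racemic substrates, partner, the single-handed free catalyst and a racemization catalyst loading between those of the east and north runs .

| flask | left-handed substrate | right-handed substrate | partner | free catalyst | racemization catalyst | remark | time |
|---|---|---|---|---|---|---|---|
| east | 0.20 M | 0.20 M | 2 equiv | 15 mol% | 0.67 mol% | run made earlier |  |
| north | 0.20 M | 0.20 M | 2 equiv | 15 mol% | 1.5 mol% | run made earlier |  |
| flask | 0.20 M | 0.20 M | 2.00 equiv | 15 mol% | 1 mol% |  | 25 min |

- east (time / min: left-handed product / %, right-handed product / %): 1.50: 13.1, 8.7; 3.00: 18.4, 11.8; 6.00: 23.8, 14.3; 10.0: 26.2, 17.0; 20.0: 28.8, 18.7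
- north (time / min: left-handed product / %, right-handed product / %): 4.00: 21.0, 13.0; 8.00: 25.4, 15.5; 12.0: 27.6, 17.6; 15.0: 28.1, 17.7; 20.0: 29.4, 17.7

(readings scatter by 0.5 percentage points)

- free catalyst is single-handed; left-handed substrate and right-handed substrate are mirror images of each other, charged as a racemate, each of them at the stated concentration
- an excess is the difference of the two amounts in percent of their sum
- an excess is below zero if the other one leads

- left-handed product and right-handed product together, in percent of the left-handed substrate and right-handed substrate charged together, at 25 min
- excess of left-handed product over right-handed product in the product at 25 min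
- whether the exchange between left-handed substrate and right-handed substrate keeps pace with the reaction: how far the product's excess at 25 min gets from its value without exchange to its value with instant exchange (above 80% keeps pace, below 20% hardly takes part, else lags behind)

Descend the ladder from exchange to stall. First rung: pool both readings at 20.0 min and divide left-handed by right-handed product. This gives 1.60. Call it s, the selectivity factor: the ratio in which the two products form while the substrates stand level. The first east reading gives 1.51, so the ratio holds roughly steady. Now test the opposite case. Two substrates that never exchange keep the ratio of the logarithms of their unconsumed fractions constant. Here it climbs from 1.59 to 1.93. So I judge that exchange keeps pace, and the excess is (s−1)/(s+1), or 23.0%.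

Second rung: the east run starts at a mean 0.145 min⁻¹. Third rung: the north run ends at 0.00237 min⁻¹, which is 61.2 times slower. Yet the readings of the north run leave 52.9% of the two substrates unconverted at 20.0 min, so I infer that another concentration has fallen. The readings do not name it. Extend that late rate from the mean yield at 20.0 min to reach 48.5%.

The forecast gave 48.5%, 23% and keeps pace: “With no such fall, and little dependence on loading, exchange keeps pace”.

The flask gives 47.9%, 23.0% and keeps pace, getting 90% of the way. At 25.0 min, partner stands at 0.738% of its charge, the limiting reagent, while free catalyst stands at 100%. Apply s to the yield: the left-handed share is 29.5%, and the flask holds 29.5%.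

    partner + free catalyst + left-handed substrate → free catalyst + left-handed product (k = 0.408 M⁻² s⁻¹)
    2 racemization catalyst ⇌ resting dimer (K = 11000 M⁻¹, k = 38.1 M⁻¹ s⁻¹)
    left-handed substrate + racemization catalyst ⇌ right-handed substrate + racemization catalyst, rate k3*[racemization catalyst]*[left-handed substrate] forward; the back reaction follows from the equilibrium constant (k = 65.7 M⁻¹ s⁻¹)
    partner + free catalyst + right-handed substrate → free catalyst + right-handed product (k = 0.252 M⁻² s⁻¹)
    2 partner → homo dimer (k = 0.0106 M⁻¹ s⁻¹)

Take the neighbour flask with 38 mol% of free catalyst. There s gives an excess of 23.0% and, from its yield of 66.1%, 40.7% left-handed product. The computed flask gives 22.1% and 40.4%.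

The readings stem from a simulated flask with made-up constants, and the scatter is random.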